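**Retrosynthetic overview**
- The target comes from its bis(benzyl ether) by hydrogenolysis in the last step.
- The tetrahydrofuran ring comes from a C2-symmetric, all-trans 3,6-diaryl-4,5-dimethyl-1,2-dioxane by phosphine-mediated deoxygenative ring contraction (six to five); SN2 inversion at one benzylic carbon creates the 2,3-cis/2,5-cis pattern.
- The dioxane comes from two molecules of an (E)-propenylarene and O2 by a chiral-anion-controlled radical-cation [2+2+2] cyclooxygenation (new), which forms the central C–C bond and sets all four stereocentres.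
- The propenylarene comes from 4-chlorophenol (dibromination, copper-catalysed methoxylation, benzylation) and (E)-propenylboronic acid (Suzuki coupling).
- Ring order: the aryl rings are bought; the 1,2-dioxane ring is made first and then contracted to the tetrahydrofuran.

Assumption: the sense of induction of the chiral anion in step 5 cannot be predicted with certainty; the anion enantiomer is chosen to deliver dioxane 7 (checked by X-ray or by correlation with the target).

**Step 1**
Reactants: 1 4-chlorophenol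
Product: 2 2,6-dibromo-4-chlorophenol
Conditions: Br2 (2.1 equiv), AcOH, 15–20 °C
Reagents that add atoms: bromine, BrBr
Why: Electrophilic aromatic bromination; the hydroxyl group directs to both ortho positions because the para position is blocked by chlorine.

**Step 2**
Reactants: 2 2,6-dibromo-4-chlorophenol
Product: 3 4-chloro-2,6-dimethoxyphenol
Conditions: NaOMe (6 equiv, 30% in MeOH), CuCl (15 mol%), DMF, 110 °C; then aq. HCl
Reagents that add atoms: sodium methoxide, [Na+].[O-]C
Why: Ullmann-type methoxylation catalysed by monovalent copper, as practised on 2,6-dibromo-4-methylphenol and 3,5-dibromo-4-hydroxybenzaldehyde; the two C–Br bonds react while the unactivated C–Cl bond of the electron-rich phenoxide is inert.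

**Step 3**
Reactants: 3 4-chloro-2,6-dimethoxyphenol
Product: 4 2-(benzyloxy)-5-chloro-1,3-dimethoxybenzene
Conditions: BnBr (1.2 equiv), K2CO3 (2 equiv), DMF, 60 °C
Reagents that add atoms: benzyl bromide, BrCc1ccccc1
Why: Williamson ether synthesis; the benzyl ether blocks phenoxyl-radical and quinone-methide chemistry in the oxidative step that follows.

**Step 4**
Reactants: 4 2-(benzyloxy)-5-chloro-1,3-dimethoxybenzene; 5 (E)-prop-1-en-1-ylboronic acid (1.5 equiv)
Product: 6 2-(benzyloxy)-1,3-dimethoxy-5-[(1E)-prop-1-en-1-yl]benzene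
Conditions: Pd(OAc)2 (2 mol%), 2-dicyclohexylphosphino-2',6'-dimethoxybiphenyl (SPhos, 4 mol%), K3PO4 (3 equiv), toluene/H2O 10:1, 90 °C
Reagents that add atoms: none
Why: Suzuki–Miyaura coupling; the bulky electron-rich biarylphosphine lets zerovalent palladium insert into the unhindered aryl chloride, and the alkenyl group transfers with retention of E geometry.

**Step 5**
Reactants: 6 2-(benzyloxy)-1,3-dimethoxy-5-[(1E)-prop-1-en-1-yl]benzene (two molecules)
Product: 7 (3S,4S,5S,6S)-3,6-bis[4-(benzyloxy)-3,5-dimethoxyphenyl]-4,5-dimethyl-1,2-dioxane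
Conditions: 9-mesitylthioxanthylium salt of the IDPi anion [N,N'-bis(trifluoromethanesulfonyl) imidodiphosphorimidate from 3,3'-bis[3,5-bis(trifluoromethyl)phenyl]-1,1'-bi-2-naphthol] (2 mol%; the enantiomer that gives the (3S,4S,5S,6S)-dioxane), O2 (1 atm), CH2Cl2 (0.1 M), −78 °C, green LEDs (525 nm); recrystallise
Reagents that add atoms: dioxygen, O=O
Why: Proposed new method: enantioselective aerobic radical-cation [2+2+2] cyclooxygenation under chiral-counteranion control — the excited thioxanthylium cation oxidises 6 to its radical cation, which stays paired with the confined chiral anion while a second molecule of 6 attacks head-to-head (β–β bond, setting C4 and C5 with the methyls threo); the 1,4-distonic bis-benzylic radical cation is trapped by triplet O2 and closes through a chair transition state with all four substituents equatorial (setting C3 and C6), and the dioxane radical cation is reduced by 6 or by the thioxanthyl radical; the closest known reaction types are the racemic electron-transfer cyclooxygenation of electron-rich arylalkenes to 1,2-dioxanes and the IDPi-paired photoredox radical-cation [2+2] cyclodimerisation of anethole-type alkenes, which has the same enantio-determining C–C bond formation.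

**Step 6**
Reactants: 7 (3S,4S,5S,6S)-3,6-bis[4-(benzyloxy)-3,5-dimethoxyphenyl]-4,5-dimethyl-1,2-dioxane
Product: 9 (2R,3S,4S,5S)-2,5-bis[4-(benzyloxy)-3,5-dimethoxyphenyl]-3,4-dimethyltetrahydrofuran, via cyclic triphenyldioxaphosphorane 8 (not isolated)
Conditions: PPh3 (1.3 equiv), toluene, 80 °C
Reagents that add atoms: none
Why: Phosphine-mediated deoxygenative ring contraction of a 1,2-dioxane (Mitsunobu-like): trivalent phosphorus inserts into the O–O bond to give 8, which ionises to an alkoxyphosphonium alkoxide and closes by 5-exo-tet SN2 with loss of Ph3P=O; inversion at one benzylic carbon (S to R) gives the 2,3-cis, 3,4-trans, 4,5-trans ring, and because 7 is C2-symmetric either oxygen or benzylic carbon gives the same product.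

**Step 7**
Reactants: 9 (2R,3S,4S,5S)-2,5-bis[4-(benzyloxy)-3,5-dimethoxyphenyl]-3,4-dimethyltetrahydrofuran
Product: 10 4,4'-[(2R,3S,4S,5S)-3,4-dimethyltetrahydrofuran-2,5-diyl]bis(2,6-dimethoxyphenol)
Conditions: H2 (1 atm), 10% Pd/C, EtOAc, 20 °C, stopped at full conversion
Reagents that add atoms: none
Why: Hydrogenolysis of the two aryl benzyl ethers, which is faster than cleavage of the ring benzylic C–O bonds (as in the final debenzylations I recall for related 2,5-diaryltetrahydrofuran lignans); no stereocentre is touched.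

**Compound list**
1 | 4-chlorophenol | Oc1ccc(Cl)cc1 | starting material
2 | 2,6-dibromo-4-chlorophenol | Oc1c(Br)cc(Cl)cc1Br | intermediate
3 | 4-chloro-2,6-dimethoxyphenol | COc1cc(Cl)cc(OC)c1O | intermediate
4 | 2-(benzyloxy)-5-chloro-1,3-dimethoxybenzene | COc1cc(Cl)cc(OC)c1OCc1ccccc1 | intermediate
5 | (E)-prop-1-en-1-ylboronic acid | C/C=C/B(O)O | starting material
6 | 2-(benzyloxy)-1,3-dimethoxy-5-[(1E)-prop-1-en-1-yl]benzene | C/C=C/c1cc(OC)c(OCc2ccccc2)c(OC)c1 | intermediate
7 | (3S,4S,5S,6S)-3,6-bis[4-(benzyloxy)-3,5-dimethoxyphenyl]-4,5-dimethyl-1,2-dioxane (all-trans, C2-symmetric) | COc1cc([C@H]2OO[C@H](c3cc(OC)c(OCc4ccccc4)c(OC)c3)[C@@H](C)[C@@H]2C)cc(OC)c1OCc1ccccc1 | intermediate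
8 | (4S,5S,6S,7S)-4,7-bis[4-(benzyloxy)-3,5-dimethoxyphenyl]-5,6-dimethyl-2,2,2-triphenyl-1,3,2λ5-dioxaphosphepane | COc1cc([C@H]2OP(c3ccccc3)(c3ccccc3)(c3ccccc3)O[C@H](c3cc(OC)c(OCc4ccccc4)c(OC)c3)[C@@H](C)[C@@H]2C)cc(OC)c1OCc1ccccc1 | intermediate (not isolated)
9 | (2R,3S,4S,5S)-2,5-bis[4-(benzyloxy)-3,5-dimethoxyphenyl]-3,4-dimethyltetrahydrofuran (2,3-cis, 3,4-trans, 4,5-trans; aryl groups cis) | COc1cc([C@H]2O[C@@H](c3cc(OC)c(OCc4ccccc4)c(OC)c3)[C@@H](C)[C@@H]2C)cc(OC)c1OCc1ccccc1 | intermediate
10 | 4,4'-[(2R,3S,4S,5S)-3,4-dimethyltetrahydrofuran-2,5-diyl]bis(2,6-dimethoxyphenol) | COc1cc([C@H]2O[C@@H](c3cc(OC)c(O)c(OC)c3)[C@@H](C)[C@@H]2C)cc(OC)c1O | target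

**Totals**
Total step count: 7. Longest linear sequence: 7 steps (1 to 10).

**Steps most likely to fail**

Step 5 (the new cyclooxygenation). Risks are oxidative C=C cleavage to the aldehyde, cyclobutane formation instead of O2 capture, and low er or dr. The fallback sets out from 6 and comes back at 7, using two known reaction types. Compound 6 is first cyclodimerised under argon with the same kind of thioxanthylium/IDPi ion pair (IDPi enantiomer as required for F1; green light, CH2Cl2, low temperature), the known chiral-counteranion radical-cation [2+2] of anethole-type alkenes. This gives the trans,anti,trans cyclobutane (1R,2R,3S,4S)-1,2-bis[4-(benzyloxy)-3,5-dimethoxyphenyl]-3,4-dimethylcyclobutane F1. F1 is then ring-expanded by the known electron-transfer photooxygenation of 1,2-diarylcyclobutanes (2,4,6-triphenylpyrylium tetrafluoroborate, 5 mol%, O2, CH2Cl2, blue LEDs, −20 °C). The Ar–CH–CH–Ar bond of the cyclobutane radical cation opens, the methyl-bearing centres are untouched, and O2 capture with chair closure gives 7.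

Step 6 (ring contraction). Risks are SN1 scrambling at the electron-rich benzylic carbon, or elimination of the alkoxyphosphonium to a γ-hydroxy ketone.

Step 7 (debenzylation). The risk is hydrogenolysis of the ring benzylic C–O bonds. The fallback sets out from 3 and comes back at 10 with a fluoride-labile silyl ether in place of benzyl. Compound 3 is silylated (i-Pr3SiCl, imidazole, DMF) to (4-chloro-2,6-dimethoxyphenoxy)tri(propan-2-yl)silane F2. F2 is coupled with 5 as in step 4 to {2,6-dimethoxy-4-[(1E)-prop-1-en-1-yl]phenoxy}tri(propan-2-yl)silane F3. F3 is cyclooxygenated as in step 5 to (3S,4S,5S,6S)-3,6-bis{3,5-dimethoxy-4-[tri(propan-2-yl)silyloxy]phenyl}-4,5-dimethyl-1,2-dioxane F4. F4 is contracted with PPh3 as in step 6 to (2R,3S,4S,5S)-2,5-bis{3,5-dimethoxy-4-[tri(propan-2-yl)silyloxy]phenyl}-3,4-dimethyltetrahydrofuran F5. F5 is desilylated (Bu4NF, THF, 0 °C) to 10.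

**Further compounds**
F1 | step 5 | (1R,2R,3S,4S)-1,2-bis[4-(benzyloxy)-3,5-dimethoxyphenyl]-3,4-dimethylcyclobutane | COc1cc([C@H]2[C@H](c3cc(OC)c(OCc4ccccc4)c(OC)c3)[C@@H](C)[C@@H]2C)cc(OC)c1OCc1ccccc1
F2 | step 7 | (4-chloro-2,6-dimethoxyphenoxy)tri(propan-2-yl)silane | COc1cc(Cl)cc(OC)c1O[Si](C(C)C)(C(C)C)C(C)C
F3 | step 7 | {2,6-dimethoxy-4-[(1E)-prop-1-en-1-yl]phenoxy}tri(propan-2-yl)silane | C/C=C/c1cc(OC)c(O[Si](C(C)C)(C(C)C)C(C)C)c(OC)c1
F4 | step 7 | (3S,4S,5S,6S)-3,6-bis{3,5-dimethoxy-4-[tri(propan-2-yl)silyloxy]phenyl}-4,5-dimethyl-1,2-dioxane | COc1cc([C@H]2OO[C@H](c3cc(OC)c(O[Si](C(C)C)(C(C)C)C(C)C)c(OC)c3)[C@@H](C)[C@@H]2C)cc(OC)c1O[Si](C(C)C)(C(C)C)C(C)C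
F5 | step 7 | (2R,3S,4S,5S)-2,5-bis{3,5-dimethoxy-4-[tri(propan-2-yl)silyloxy]phenyl}-3,4-dimethyltetrahydrofuran | COc1cc([C@H]2O[C@@H](c3cc(OC)c(O[Si](C(C)C)(C(C)C)C(C)C)c(OC)c3)[C@@H](C)[C@@H]2C)cc(OC)c1O[Si](C(C)C)(C(C)C)C(C)C
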